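All runs come from a simulation on assumed constants, and the scatter is random.

**Two rates.** Two rates compete for the single product in these flasks: its making from substrate and its loss to double product. The flask asked about is charged with more substrate than either earlier run.

| setting | north-east | south-east | flask |
|---|---|---|---|
| substrate | 0.050 M | 0.075 M | 0.10 M |
| gas | 48 mM (held) | 48 mM (held) | 48 mM (held) |
| remark | run made earlier | run made earlier |  |
| time |  |  | 5.0 d |

| north-east: time / d | north-east: single product / % | south-east: time / d | south-east: single product / % |
|---|---|---|---|
| 0.333 | 34 | 0.333 | 33 |
| 0.625 | 44 | 0.625 | 41 |
| 1.04 | 44 | 1.04 | 44 |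
| 2.00 | 46 | 2.00 | 43 |
| 4.00 | 40 | 4.00 | 42 |

(standard deviation of a reading: 1.5 percentage points)

1. time, not beyond 5.0 d, at which the flask holds most single product
2. the amount of single product, in percent of the substrate charged, at that time

- at the start none of reagent is dissolved
- steps under discussion: gas <-> reagent; reagent + single product -> double product; substrate + reagent -> other mono adduct; substrate + reagent -> single product; reagent + other mono adduct -> double product

**Substrate charge.** If reagent stays near its saturation value of 48 mM, each step is pseudo-first-order, and by hand the percent curve ignores the charge. The runs at 0.050 M and 0.075 M both read 44% at 1.04 d, so I carried their pooled curve to 0.10 M, beyond both charges.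

**Reaction time.** The pooled fall from 2.00 d to 4.00 d gave me a loss constant k = 0.0410 /d. Run back to zero time, it gave a selectivity S = 48.3%, the share of spent substrate that becomes single product. The first readings then gave a substrate constant K = 3.55 /d.

With a the share of substrate left and y the share of single product, the gain is SKa and the loss is ky. They are equal where a/y reaches the crossing ratio X = k/(SK) = 0.0239. At the first reading of the two earlier runs, a/y reckoned from S stood near 0.915, far above X, so gain led. Since a/y falls as the run goes on, y peaks at the crossing, which I reckoned at 1.27 d and 45.8%.

**The forecast.** The forecast gave 1.3 d (0.8 d to 2.2 d) and 44.5% (42% to 47%), a height below mine, and said: “The maximum is broad, so the time is poorly defined.”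

**The result.** The flask reached 44.5% at 1.22 d.

    gas ⇌ reagent, rate k1*(csat - [reagent]) (kL = 3.60 × 10⁻⁴ /s)
    reagent + single product → double product (k = 7.20 × 10⁻⁶ /M/s)
    substrate + reagent → other mono adduct (k = 6.10 × 10⁻⁴ /M/s)
    substrate + reagent → single product (k = 5.20 × 10⁻⁴ /M/s)
    reagent + other mono adduct → double product (k = 0.00140 /M/s)

**Past crossing.** In the flask, a/y was 0.413 at 0.500 d, above X, and single product stood at 38.4%, still short of its peak. At the best time a/y was 0.0138, below the X I had read from the scattered runs. The neighbouring flask, the same flask read at 3.0 d, held 0% substrate, so its a/y lay below X, on the losing side of the crossing. It held 42.5% single product, down from a highest amount of 44.5%.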